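**Assumption (one line):** atoms carry geranylgeranyl locants (C1′ = ArCH2, C2′ = ring CH, C6′/C10′ = CHBr, C7′/C11′ = C–CH3, C14′ = ester carbinol, C15′ = C(CH3)2–O); the target SMILES then reads 2′R,6′S,7′S,10′R,11′R,14′S. The 10′-Br/11′-O pair is syn, so it cannot come from anti bromoetherification of a 10′E-olefin; C10′–Br is made by a radical route instead.

## Retrosynthetic overview

1. Bromocyclohexene (last ring): C2′–C7′ and C6′–Br by transannular bromonium π-cyclisation of a 19-membered macrolactone diene, Br+ generated anodically from bromide; then phenol deprotection.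
2. C10′–Br: photochemical deoxygenative radical bromination of the macrocyclic C10′ alcohol (from the ketone), face set by the adjacent THP ring.
3. Macrolactone ring (second ring): C8′–C9′ bond by intramolecular enolate allylation of a methyl ketone with an (E)-allylic bromide (SeO2/Appel on the geranyl terminus).
4. Ester C14′O–C(=O)Ar: mixed-anhydride esterification of the THP keto-alcohol with 3-geranyl-4-hydroxybenzoic acid (methyl 4-hydroxybenzoate + geranyl bromide).
5. THP ring (first ring; C11′ bought, C14′): (R)-linalool → epoxidation/6-endo cyclisation → pyranoid oxide, then Wacker oxidation. Ring order: THP → macrolactone → carbocycle.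

## Route

**Step 1**
Reactants: 1, (R)-(−)-linalool
Product: 2, (3S,6R)-2,2,6-trimethyl-6-vinyltetrahydro-2H-pyran-3-ol (pyranoid linalool oxide, 3-OH trans to 6-vinyl)
Conditions: m-CPBA, CH2Cl2, 0 °C; then p-TsOH (cat.), rt; chromatography
Reagents that add atoms: m-CPBA, OOC(=O)c1cccc(Cl)c1 (one O)
Why: Prilezhaev epoxidation of the trisubstituted alkene and acid-catalysed 6-endo (Markovnikov) epoxide opening by the tertiary OH give the known pyranoid oxides (minor to the furanoid oxides, all separable); C6 (future C11′) is the untouched linalool stereocentre, C3 (future C14′) comes from the epoxide with no facial bias, and the 3S epimer is isolated.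

**Step 2**
Reactants: 2, (3S,6R)-2,2,6-trimethyl-6-vinyltetrahydro-2H-pyran-3-ol
Product: 3, 1-[(2R,5S)-5-hydroxy-2,6,6-trimethyltetrahydro-2H-pyran-2-yl]ethan-1-one
Conditions: Pd(Quinox)Cl2 (5 mol %), AgSbF6, aq. t-BuOOH, CH2Cl2, rt
Reagents that add atoms: tert-butyl hydroperoxide, CC(C)(C)OO (ketone O)
Why: Markovnikov Tsuji–Wacker oxidation under Sigman's Pd(Quinox)/TBHP conditions converts the vinyl group next to the tertiary ether into the methyl ketone without touching either stereocentre.

**Step 3**
Reactants: 4, methyl 4-hydroxybenzoate; 5, geranyl bromide [(2E)-1-bromo-3,7-dimethylocta-2,6-diene]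
Product: 6, methyl 3-[(2E)-3,7-dimethylocta-2,6-dien-1-yl]-4-hydroxybenzoate
Conditions: NaH, toluene, 0 °C → rt; then 5, rt
Reagents that add atoms: none
Why: ortho-C-allylation of the sodium phenoxide as a tight ion pair in a non-polar solvent (SN2 at the primary allylic bromide, 2E geometry kept) is the known direct entry to 3-geranyl-4-hydroxybenzoates.

**Step 4**
Reactants: 6, methyl 3-geranyl-4-hydroxybenzoate
Product: 7, 3-[(2E)-3,7-dimethylocta-2,6-dien-1-yl]-4-hydroxybenzoic acid
Conditions: LiOH, THF/MeOH/H2O, 50 °C; then aq. HCl
Reagents that add atoms: lithium hydroxide/water, [Li+].[OH-] (one O)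
Why: Standard BAc2 saponification of a methyl benzoate; nothing else in the molecule is base-sensitive.

**Step 5**
Reactants: 7, 3-geranyl-4-hydroxybenzoic acid; 3, THP keto-alcohol
Product: 8, (3S,6R)-6-acetyl-2,2,6-trimethyltetrahydro-2H-pyran-3-yl 3-[(2E)-3,7-dimethylocta-2,6-dien-1-yl]-4-(pivaloyloxy)benzoate
Conditions: PivCl (2.1 equiv), Et3N, DMAP (cat.), CH2Cl2, 0 °C → rt; then 3, DMAP, toluene, 70 °C
Reagents that add atoms: pivaloyl chloride, CC(C)(C)C(=O)Cl (pivaloyl group)
Why: PivCl gives the aryl pivalate and the mixed pivalic anhydride in one pot, and DMAP-mediated acyl transfer to the hindered C14′-OH occurs at the less hindered aroyl carbonyl (mixed-anhydride esterification); the carbinol C–O bond is not broken, so C14′ is retained.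

**Step 6**
Reactants: 8, geranyl keto-ester
Product: 9, (3S,6R)-6-acetyl-2,2,6-trimethyltetrahydro-2H-pyran-3-yl 3-[(2E,6E)-8-hydroxy-3,7-dimethylocta-2,6-dien-1-yl]-4-(pivaloyloxy)benzoate
Conditions: SeO2 (0.3 equiv), t-BuOOH, salicylic acid (cat.), CH2Cl2, 0 °C → rt
Reagents that add atoms: selenium dioxide, O=[Se]=O, with tert-butyl hydroperoxide, CC(C)(C)OO, as terminal oxidant (one O)
Why: SeO2 allylic oxidation (ene reaction then [2,3]-shift) is selective for the E-methyl of the terminal, most electron-rich trisubstituted alkene, giving the (6′E)-allylic alcohol at C8′.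

**Step 7**
Reactants: 9, allylic alcohol
Product: 10, (3S,6R)-6-acetyl-2,2,6-trimethyltetrahydro-2H-pyran-3-yl 3-[(2E,6E)-8-bromo-3,7-dimethylocta-2,6-dien-1-yl]-4-(pivaloyloxy)benzoate
Conditions: CBr4, PPh3, CH2Cl2, 0 °C
Reagents that add atoms: carbon tetrabromide, BrC(Br)(Br)Br (Br)
Why: Appel bromination of a primary allylic alcohol proceeds by SN2 without allylic transposition or E/Z erosion and tolerates the ketone and esters.

**Step 8**
Reactants: 10, keto allylic bromide
Product: 11, 19-membered macrolactone: C9′ (former acetyl CH3) bonded to C8′, 10′-ketone, 2′E,6′E, 11′R,14′S, phenol as pivalate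
Conditions: KHMDS, THF, −78 → 0 °C, 2 mM (syringe-pump addition)
Reagents that add atoms: none
Why: Only the acetyl CH3 is enolisable (C11′ is quaternary, the benzoate and pivalate have no α-H), so the single potassium enolate closes the ring by intramolecular SN2 C-allylation at the primary allylic bromide under high dilution (macrocyclic enolate alkylation), with alkene geometry kept.

**Step 9**
Reactants: 11, macrocyclic ketone
Product: 12, macrocyclic C10′ alcohol (both C10′ epimers)
Conditions: NaBH4, CeCl3·7H2O, MeOH/THF, −20 °C
Reagents that add atoms: none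
Why: Luche-type borohydride reduction of the ketone leaves the esters intact; the carbinol configuration is irrelevant because both epimers converge on one radical in step 10.

**Step 10**
Reactants: 12, macrocyclic C10′ alcohol
Product: 13, macrocyclic (10′R)-bromide (2′E,6′E, 11′R,14′S, phenol pivalate)
Conditions: N-aryl benzoxazolium tetrafluoroborate (NHC precursor), pyridine, MTBE, rt; then Ir(ppy)2(dtbbpy)PF6 (2 mol %), quinuclidine, BrC(CH3)(CO2Et)2 (3 equiv), MTBE/DMA, 450 nm LEDs, rt
Reagents that add atoms: diethyl 2-bromo-2-methylmalonate, CCOC(=O)C(C)(Br)C(=O)OCC (Br)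
Why: Proposed new method: the alcohol–NHC adduct is photo-oxidised by *Ir(III), α-deprotonated and β-fragmented to release the C10′ radical, which abstracts Br from the hindered bromomalonate while Ir(II) reduces the tertiary malonyl radical (too hindered and stabilised to add to the trisubstituted alkenes) to close the cycle; C10′ is set by substrate control, the C9′ chain lying on the ring-oxygen side of the equatorial C10′ and the axial C11′-methyl blocking one lobe so the bulky donor delivers Br to the other face (10′R, epimer removed by chromatography); closest known chemistry is NHC-mediated photoredox deoxygenative radical generation from alcohols (used for C–C coupling) combined with photoredox decarboxylative bromination using bromomalonates.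

**Step 11**
Reactants: 13, macrocyclic (10′R)-bromide
Product: 14, 4-O-pivalate of the target
Conditions: n-Bu4NBr (1.2 equiv, slow addition), n-Bu4NPF6, HFIP/CH2Cl2 (3:1), graphite(+)/Pt(−), undivided cell, constant current, 2.2 F/mol, 0 °C
Reagents that add atoms: tetrabutylammonium bromide, [Br-].CCCC[N+](CCCC)(CCCC)CCCC (Br)
Why: Proposed new method: anodic oxidation of bromide in HFIP supplies a low steady-state concentration of an HFIP-activated Br+ donor (cathodic H2 evolution supplies the alkoxide base) that forms the bromonium at the more electron-rich 6′E-olefin, and anti, chair-like transannular attack by the 2′E-olefin forms C2′–C7′ with 6′-Br equatorial, 7′-CH3 axial and 2′-CH2Ar equatorial before C4′–H loss gives the C3′=C4′ alkene, the olefin face being selected by the macrocycle fold imposed by C10′, C11′ and C14′ (the pivalate prevents chroman formation and arene bromination); closest known chemistry is bromonium-induced polyene cyclisation with BDSB or NBS/HFIP and electrochemical bromolactonisation/etherification by anodic bromide oxidation.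

**Step 12**
Reactants: 14, 4-O-pivalate of the target
Product: 15, target
Conditions: K2CO3, MeOH/THF, 0 °C → rt
Reagents that add atoms: none
Why: Methanolysis of the phenolic pivalate is far faster than that of the hindered secondary-alkyl benzoate (further deactivated once the para-phenoxide forms), and both neopentyl-type secondary bromides resist SN2/E2 under these conditions (the equatorial 6′-Br has no antiperiplanar β-H), so no stereocentre is disturbed.

## Compound list

1 | (R)-(−)-linalool | C=C[C@](C)(O)CCC=C(C)C | starting material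
2 | (3S,6R)-2,2,6-trimethyl-6-vinyltetrahydro-2H-pyran-3-ol | C=C[C@@]1(C)CC[C@H](O)C(C)(C)O1 | intermediate
3 | 1-[(2R,5S)-5-hydroxy-2,6,6-trimethyltetrahydro-2H-pyran-2-yl]ethan-1-one | CC(=O)[C@@]1(C)CC[C@H](O)C(C)(C)O1 | intermediate
4 | methyl 4-hydroxybenzoate | COC(=O)c1ccc(O)cc1 | starting material
5 | geranyl bromide | CC(C)=CCC/C(C)=C/CBr | starting material
6 | methyl 3-[(2E)-3,7-dimethylocta-2,6-dien-1-yl]-4-hydroxybenzoate | COC(=O)c1ccc(O)c(C/C=C(\C)CCC=C(C)C)c1 | intermediate
7 | 3-[(2E)-3,7-dimethylocta-2,6-dien-1-yl]-4-hydroxybenzoic acid | OC(=O)c1ccc(O)c(C/C=C(\C)CCC=C(C)C)c1 | intermediate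
8 | (3S,6R)-6-acetyl-2,2,6-trimethyltetrahydro-2H-pyran-3-yl 3-geranyl-4-(pivaloyloxy)benzoate | CC(=O)[C@@]1(C)CC[C@H](OC(=O)c2ccc(OC(=O)C(C)(C)C)c(C/C=C(\C)CCC=C(C)C)c2)C(C)(C)O1 | intermediate
9 | 8′-hydroxy analogue of 8 (2′E,6′E) | CC(=O)[C@@]1(C)CC[C@H](OC(=O)c2ccc(OC(=O)C(C)(C)C)c(C/C=C(\C)CC/C=C(\C)CO)c2)C(C)(C)O1 | intermediate
10 | 8′-bromo analogue of 8 (2′E,6′E) | CC(=O)[C@@]1(C)CC[C@H](OC(=O)c2ccc(OC(=O)C(C)(C)C)c(C/C=C(\C)CC/C=C(\C)CBr)c2)C(C)(C)O1 | intermediate
11 | 19-membered 10′-keto macrolactone (2′E,6′E,11′R,14′S), phenol pivalate | O=C1CC/C(C)=C/CC/C(C)=C/Cc2cc(ccc2OC(=O)C(C)(C)C)C(=O)O[C@H]3CC[C@@]1(C)OC3(C)C | intermediate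
12 | 10′-hydroxy macrolactone (C10′ epimers) | OC1CC/C(C)=C/CC/C(C)=C/Cc2cc(ccc2OC(=O)C(C)(C)C)C(=O)O[C@H]3CC[C@@]1(C)OC3(C)C | intermediate
13 | (10′R)-bromo macrolactone (2′E,6′E,11′R,14′S), phenol pivalate | Br[C@@H]1CC/C(C)=C/CC/C(C)=C/Cc2cc(ccc2OC(=O)C(C)(C)C)C(=O)O[C@H]3CC[C@@]1(C)OC3(C)C | intermediate
14 | 4-O-pivalate of the target | CC1=CC[C@H](Br)[C@@]2(C)CC[C@@H](Br)[C@@]3(C)CC[C@H](OC(=O)c4ccc(OC(=O)C(C)(C)C)c(c4)C[C@H]12)C(C)(C)O3 | intermediate
15 | target | CC1=CC[C@H](Br)[C@@]2(C)CC[C@@H](Br)[C@@]3(C)CC[C@H](OC(=O)c4ccc(O)c(c4)C[C@H]12)C(C)(C)O3 | target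

## Summary

**Total steps:** 12. **Longest linear sequence:** 10 (steps 3–12 from 4/5; equally steps 1, 2, 5–12 from linalool).

**Three steps most likely to fail:**

1. **Step 11 (proposed new, electrochemical transannular bromocyclisation).** Risks are the wrong olefin face, dibromide or bromonium formation at C2′=C3′, and exocyclic or tetrasubstituted olefin isomers on proton loss. Fallback (known chemistry, different C–C bond-forming mechanism): Hg(OTf)2·PhNMe2-mediated transannular cation–olefin cyclisation to the C6′ organomercurial, then bromodemercuration (LiBr; Br2, pyridine).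

2. **Step 10 (proposed new, photochemical deoxygenative bromination).** Risks are modest diastereoselectivity at C10′, malonyl-radical addition to the alkenes, and 1,5-H transfer from the C7′ methyl. Fallback (known chemistry): drop the radical step and make C10′–Br and O–C11′ together by stereospecific anti 6-exo bromoetherification (TBCO or NBS) of a 10′Z-olefin carrying the free C15′-OH, with C14′ taken from L-glutamic acid-derived (S)-5-(2-hydroxypropan-2-yl)dihydrofuran-2(3H)-one; anti addition to the Z-olefin gives the 10′R,11′R pair directly.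

3. **Step 8 (19-membered ring by ketone-enolate allylation).** Risks are O-alkylation, oligomerisation and proton transfer leading to dialkylation. Fallback: reverse the order, with intermolecular allylation of the dianion of 3 by the allylic bromide prepared from ester 6, then saponification and Yamaguchi macrolactonisation onto C14′-OH.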